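**Retrosynthetic overview**
1. Target 30 ⇒ hydrogenolysis of one O‑benzyl group ⇐ acid 29 ⇐ Pinnick oxidation of depside aldehyde 28.
2. 28 ⇒ aryl ester C–O disconnection into A‑ring acid 17 (as acid chloride 27) and B‑ring phenol 26 (2,4‑dihydroxy‑6‑pentylbenzaldehyde).
3. A ring: 17 ⇐ aldehyde 13 ⇐ symmetric 2‑chloro‑1,3‑dimethoxy‑5‑propylbenzene 11 (Cl placed by directed ortho‑metalation, so formylation has only one possible site) ⇐ 5‑propylresorcinol 8.
4. Both carbocycles come from the same annulation: dimethyl malonate 1 plus an (E)‑alk‑3‑en‑2‑one (2 or 18) by intermolecular Michael addition then Dieckmann/Claisen ring closure, followed by aromatisation and decarboxylation (→ 8 and → 24).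
5. Ring order: A‑ring carbocycle first (steps 1–2), B‑ring carbocycle second (steps 10–11); the two arenes are joined in step 14; no other rings are formed.

Assumption: the target has no stereocentre (it is achiral), so there is no enantiomer to control; intermediates 3–5, 12 and 19–21 are racemic and their stereocentres are destroyed again.

**Route**

Step 1
Reactants: 1 dimethyl malonate; 2 (E)-hept-3-en-2-one
Product: 4 methyl 2-hydroxy-4-oxo-6-propylcyclohex-2-ene-1-carboxylate, via Michael adduct 3 (not isolated)
Conditions: NaOMe (1.1 equiv), MeOH, reflux, 4 h; then 1 M HCl, 0 °C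
Reagents that add atoms: none
Why: Intermolecular Michael addition of the malonate enolate to the enone makes the key C–C bond, and the methyl‑ketone enolate then closes the ring by intramolecular Claisen (Dieckmann) condensation, driven by the stabilised β‑diketone enolate; the two stereocentres form racemic and are erased in step 2.

Step 2
Reactants: 4 methyl 2-hydroxy-4-oxo-6-propylcyclohex-2-ene-1-carboxylate
Product: 6 methyl 2,4-dihydroxy-6-propylbenzoate, via bromo dione 5 (not isolated)
Conditions: Br2 (1.0 equiv), DMF, 0 °C, 1 h; then 80 °C, 12 h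
Reagents that add atoms: none
Why: Halogenation–dehydrohalogenation aromatisation: the enolised 1,3‑dione is brominated and the bromo dione loses HBr on heating and tautomerises to the resorcylate, one equivalent of Br2 supplying the two‑electron oxidation.

Step 3
Reactants: 6 methyl 2,4-dihydroxy-6-propylbenzoate
Product: 8 5-propylbenzene-1,3-diol, via divarinic acid 7 (not isolated)
Conditions: 2.5 M NaOH, MeOH, reflux, N2, 4 h; then conc. HCl to pH 1, 60 °C, 1 h
Reagents that add atoms: none
Why: Ester saponification followed by protodecarboxylation, which is easy for a 2,4‑dihydroxybenzoic acid because the ipso carbon is ortho and para to hydroxyl groups, gives the symmetric resorcinol.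

Step 4
Reactants: 8 5-propylbenzene-1,3-diol
Product: 9 1,3-dimethoxy-5-propylbenzene
Conditions: Me2SO4 (2.5 equiv), K2CO3 (3 equiv), acetone, reflux, 12 h
Reagents that add atoms: dimethyl sulfate COS(=O)(=O)OC
Why: Williamson ether synthesis (double O‑methylation of the phenoxides) gives an arene whose C2 is flanked by two directing methoxy groups.

Step 5
Reactants: 9 1,3-dimethoxy-5-propylbenzene
Product: 11 2-chloro-1,3-dimethoxy-5-propylbenzene, via aryllithium 10 (not isolated)
Conditions: n-BuLi (1.2 equiv), THF, 0 °C → rt, 2 h; then C2Cl6 (1.3 equiv), −78 °C → rt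
Reagents that add atoms: hexachloroethane ClC(Cl)(Cl)C(Cl)(Cl)Cl
Why: Directed ortho‑metalation occurs at the carbon between the two methoxy groups and electrophilic chlorination of the aryllithium puts chlorine there with complete regiocontrol.

Step 6
Reactants: 11 2-chloro-1,3-dimethoxy-5-propylbenzene
Product: 13 3-chloro-2,4-dimethoxy-6-propylbenzaldehyde, via α-chloro ether 12 (not isolated)
Conditions: Cl2CHOMe (1.5 equiv), TiCl4 (2.2 equiv), CH2Cl2, −10 → 0 °C, 2 h; then ice/H2O
Reagents that add atoms: dichloromethyl methyl ether COC(Cl)Cl; water O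
Why: Rieche formylation (Friedel–Crafts‑type electrophilic aromatic substitution): the two free ring positions are equivalent by symmetry and activated ortho/para by the methoxy groups, so only one aldehyde can form.

Step 7
Reactants: 13 3-chloro-2,4-dimethoxy-6-propylbenzaldehyde
Product: 15 3-chloro-2-hydroxy-4-methoxy-6-propylbenzaldehyde, via aryloxydichloroborane 14 (not isolated)
Conditions: BCl3 (1.2 equiv, 1 M in CH2Cl2), CH2Cl2, −78 → 0 °C, 1 h; then H2O
Reagents that add atoms: none
Why: Chelation‑controlled Lewis‑acid demethylation: BCl3 bound to the aldehyde oxygen cleaves only the neighbouring ortho methyl ether, and the para methoxy group is untouched at low temperature.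

Step 8
Reactants: 15 3-chloro-2-hydroxy-4-methoxy-6-propylbenzaldehyde
Product: 16 2-(benzyloxy)-3-chloro-4-methoxy-6-propylbenzaldehyde
Conditions: BnBr (1.3 equiv), K2CO3 (2 equiv), DMF, 60 °C, 6 h
Reagents that add atoms: benzyl bromide BrCc1ccccc1
Why: Williamson benzylation of the phenoxide masks the ortho hydroxyl for the oxidation and acylation steps.

Step 9
Reactants: 16 2-(benzyloxy)-3-chloro-4-methoxy-6-propylbenzaldehyde
Product: 17 2-(benzyloxy)-3-chloro-4-methoxy-6-propylbenzoic acid
Conditions: NaClO2 (3 equiv), NaH2PO4 (3 equiv), 2-methyl-2-butene (10 equiv), t-BuOH/THF/H2O, rt, 6 h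
Reagents that add atoms: sodium chlorite [Na+].[O-]Cl=O
Why: Pinnick oxidation converts the hindered aldehyde into the acid under buffered conditions, the alkene scavenger removing HOCl so the electron‑rich ring is not chlorinated.

Step 10
Reactants: 1 dimethyl malonate; 18 (E)-non-3-en-2-one
Product: 20 methyl 2-hydroxy-4-oxo-6-pentylcyclohex-2-ene-1-carboxylate, via Michael adduct 19 (not isolated)
Conditions: NaOMe (1.1 equiv), MeOH, reflux, 4 h; then 1 M HCl, 0 °C
Reagents that add atoms: none
Why: The same intermolecular Michael addition/Dieckmann (Claisen) annulation as in step 1 builds the B‑ring carbocycle; the stereocentres form racemic and are erased in step 11.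

Step 11
Reactants: 20 methyl 2-hydroxy-4-oxo-6-pentylcyclohex-2-ene-1-carboxylate
Product: 22 methyl 2,4-dihydroxy-6-pentylbenzoate, via bromo dione 21 (not isolated)
Conditions: Br2 (1.0 equiv), DMF, 0 °C, 1 h; then 80 °C, 12 h
Reagents that add atoms: none
Why: Bromination–dehydrobromination aromatisation of the cyclic 1,3‑dione, as in step 2, is the established way to methyl olivetolate.

Step 12
Reactants: 22 methyl 2,4-dihydroxy-6-pentylbenzoate
Product: 24 5-pentylbenzene-1,3-diol, via olivetolic acid 23 (not isolated)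
Conditions: 2.5 M NaOH, MeOH, reflux, N2, 4 h; then conc. HCl to pH 1, 60 °C, 1 h
Reagents that add atoms: none
Why: Saponification and protodecarboxylation of the β‑resorcylic acid, which occurs readily under these conditions, are run to completion to give olivetol cleanly.

Step 13
Reactants: 24 5-pentylbenzene-1,3-diol
Product: 26 2,4-dihydroxy-6-pentylbenzaldehyde, via iminium chloride 25 (not isolated)
Conditions: POCl3 (1.2 equiv), DMF (1.5 equiv), MeCN, −15 °C → rt, 3 h; then H2O, 50 °C, 1 h
Reagents that add atoms: N,N-dimethylformamide CN(C)C=O; water O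
Why: Vilsmeier–Haack formylation attacks the position para to one hydroxyl and ortho to the other (the two such positions are equivalent) in preference to the hindered carbon between the hydroxyls, and the iminium salt is hydrolysed to the aldehyde.

Step 14
Reactants: 17 2-(benzyloxy)-3-chloro-4-methoxy-6-propylbenzoic acid; 26 2,4-dihydroxy-6-pentylbenzaldehyde
Product: 28 4-formyl-3-hydroxy-5-pentylphenyl 2-(benzyloxy)-3-chloro-4-methoxy-6-propylbenzoate, via acid chloride 27 (not isolated)
Conditions: (COCl)2 (1.5 equiv), DMF (cat.), CH2Cl2, 0 °C → rt, 2 h, evaporate; then 26 (1.0 equiv), Et3N (1.5 equiv), DMAP (0.1 equiv), CH2Cl2, 0 °C → rt, 12 h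
Reagents that add atoms: none
Why: Acid chloride formation then DMAP‑catalysed nucleophilic acyl substitution (esterification) at the more acidic, unchelated 4‑hydroxyl of 26, the 2‑hydroxyl being hydrogen‑bonded to the aldehyde and hindered.

Step 15
Reactants: 28 4-formyl-3-hydroxy-5-pentylphenyl 2-(benzyloxy)-3-chloro-4-methoxy-6-propylbenzoate
Product: 29 4-{[2-(benzyloxy)-3-chloro-4-methoxy-6-propylbenzoyl]oxy}-2-hydroxy-6-pentylbenzoic acid
Conditions: NaClO2 (3 equiv), NaH2PO4 (3 equiv), 2-methyl-2-butene (15 equiv), t-BuOH/THF/H2O, 0 °C → rt, 6 h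
Reagents that add atoms: sodium chlorite [Na+].[O-]Cl=O
Why: Pinnick oxidation turns the salicylaldehyde into the salicylic acid at pH 3–4, conditions under which the aryl ester, benzyl ether and aryl chloride are inert and HOCl is scavenged.

Step 16
Reactants: 29 4-{[2-(benzyloxy)-3-chloro-4-methoxy-6-propylbenzoyl]oxy}-2-hydroxy-6-pentylbenzoic acid
Product: 30 4-[(3-chloro-2-hydroxy-4-methoxy-6-propylbenzoyl)oxy]-2-hydroxy-6-pentylbenzoic acid
Conditions: H2 (1 atm), 10% Pd/C, EtOAc, rt, ca. 1 h, stopped at full conversion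
Reagents that add atoms: none
Why: Catalytic hydrogenolysis removes the benzyl ether under neutral conditions at 1 atm, where the depside ester is untouched and the chlorine, flanked by two oxygens, is expected to be retained for a short reaction.

**Compound list**
1 | dimethyl malonate (dimethyl propanedioate) | COC(=O)CC(=O)OC | starting material
2 | (E)-hept-3-en-2-one | CCC/C=C/C(C)=O | starting material
3 | dimethyl 2-(2-oxoheptan-4-yl)propanedioate (racemic) | CCCC(CC(C)=O)C(C(=O)OC)C(=O)OC | intermediate
4 | methyl 2-hydroxy-4-oxo-6-propylcyclohex-2-ene-1-carboxylate (racemic; enol form of the 2,4-dione) | CCCC1CC(=O)C=C(O)C1C(=O)OC | intermediate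
5 | methyl 3-bromo-2-hydroxy-4-oxo-6-propylcyclohex-2-ene-1-carboxylate (racemic) | CCCC1CC(=O)C(Br)=C(O)C1C(=O)OC | intermediate
6 | methyl 2,4-dihydroxy-6-propylbenzoate (methyl divarinate) | CCCc1cc(O)cc(O)c1C(=O)OC | intermediate
7 | 2,4-dihydroxy-6-propylbenzoic acid (divarinic acid) | CCCc1cc(O)cc(O)c1C(=O)O | intermediate
8 | 5-propylbenzene-1,3-diol (divarinol) | CCCc1cc(O)cc(O)c1 | intermediate
9 | 1,3-dimethoxy-5-propylbenzene | CCCc1cc(OC)cc(OC)c1 | intermediate
10 | (2,6-dimethoxy-4-propylphenyl)lithium | [Li]c1c(OC)cc(CCC)cc1OC | intermediate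
11 | 2-chloro-1,3-dimethoxy-5-propylbenzene | CCCc1cc(OC)c(Cl)c(OC)c1 | intermediate
12 | 2-chloro-4-[chloro(methoxy)methyl]-1,3-dimethoxy-5-propylbenzene (racemic) | CCCc1cc(OC)c(Cl)c(OC)c1C(Cl)OC | intermediate
13 | 3-chloro-2,4-dimethoxy-6-propylbenzaldehyde | CCCc1cc(OC)c(Cl)c(OC)c1C=O | intermediate
14 | dichloro(2-chloro-6-formyl-3-methoxy-5-propylphenoxy)borane | CCCc1cc(OC)c(Cl)c(OB(Cl)Cl)c1C=O | intermediate
15 | 3-chloro-2-hydroxy-4-methoxy-6-propylbenzaldehyde | CCCc1cc(OC)c(Cl)c(O)c1C=O | intermediate
16 | 2-(benzyloxy)-3-chloro-4-methoxy-6-propylbenzaldehyde | CCCc1cc(OC)c(Cl)c(OCc2ccccc2)c1C=O | intermediate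
17 | 2-(benzyloxy)-3-chloro-4-methoxy-6-propylbenzoic acid | CCCc1cc(OC)c(Cl)c(OCc2ccccc2)c1C(=O)O | intermediate
18 | (E)-non-3-en-2-one | CCCCC/C=C/C(C)=O | starting material
19 | dimethyl 2-(2-oxononan-4-yl)propanedioate (racemic) | CCCCCC(CC(C)=O)C(C(=O)OC)C(=O)OC | intermediate
20 | methyl 2-hydroxy-4-oxo-6-pentylcyclohex-2-ene-1-carboxylate (racemic; enol form of the 2,4-dione) | CCCCCC1CC(=O)C=C(O)C1C(=O)OC | intermediate
21 | methyl 3-bromo-2-hydroxy-4-oxo-6-pentylcyclohex-2-ene-1-carboxylate (racemic) | CCCCCC1CC(=O)C(Br)=C(O)C1C(=O)OC | intermediate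
22 | methyl 2,4-dihydroxy-6-pentylbenzoate (methyl olivetolate) | CCCCCc1cc(O)cc(O)c1C(=O)OC | intermediate
23 | 2,4-dihydroxy-6-pentylbenzoic acid (olivetolic acid) | CCCCCc1cc(O)cc(O)c1C(=O)O | intermediate
24 | 5-pentylbenzene-1,3-diol (olivetol) | CCCCCc1cc(O)cc(O)c1 | intermediate
25 | N-[(2,4-dihydroxy-6-pentylphenyl)methylidene]-N-methylmethanaminium chloride | CCCCCc1cc(O)cc(O)c1C=[N+](C)C.[Cl-] | intermediate
26 | 2,4-dihydroxy-6-pentylbenzaldehyde | CCCCCc1cc(O)cc(O)c1C=O | intermediate
27 | 2-(benzyloxy)-3-chloro-4-methoxy-6-propylbenzoyl chloride | CCCc1cc(OC)c(Cl)c(OCc2ccccc2)c1C(Cl)=O | intermediate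
28 | 4-formyl-3-hydroxy-5-pentylphenyl 2-(benzyloxy)-3-chloro-4-methoxy-6-propylbenzoate | CCCCCc1cc(OC(=O)c2c(CCC)cc(OC)c(Cl)c2OCc3ccccc3)cc(O)c1C=O | intermediate
29 | 4-{[2-(benzyloxy)-3-chloro-4-methoxy-6-propylbenzoyl]oxy}-2-hydroxy-6-pentylbenzoic acid | CCCCCc1cc(OC(=O)c2c(CCC)cc(OC)c(Cl)c2OCc3ccccc3)cc(O)c1C(=O)O | intermediate
30 | 4-[(3-chloro-2-hydroxy-4-methoxy-6-propylbenzoyl)oxy]-2-hydroxy-6-pentylbenzoic acid (achiral) | CCCCCc1cc(OC(=O)c2c(CCC)cc(OC)c(Cl)c2O)cc(O)c1C(=O)O | target

**Totals and risks**
Total step count: 16. Longest linear sequence: 12 steps (steps 1–9, then 14, 15, 16).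

The three steps most likely to fail:

Step 2. The Br2/DMF aromatisation can stop at bromo dione 5 or over-brominate the ring, which lowers the yield. The fallback sets out from 4: brominate exhaustively on purpose (Br2, 3 equiv, AcOH, rt) to the aromatic, crystalline methyl 3,5-dibromo-2,4-dihydroxy-6-propylbenzoate F1, then remove both bromines by catalytic hydrodebromination (H2, Pd/C, NaOAc, MeOH). No chlorine is present at this stage, and the sequence comes back to the route at 6.

Step 14. The 2,6-disubstituted aroyl chloride 27 may acylate the phenol slowly or incompletely. The fallback sets out from 15 and 26 and drops the benzyl group: oxidise 15 directly (NaClO2, NaH2PO4, 2-methyl-2-butene) to 3-chloro-2-hydroxy-4-methoxy-6-propylbenzoic acid F2. Treat F2 and 26 with trifluoroacetic anhydride in toluene at rt, which activates the acid in situ as 3-chloro-2-hydroxy-4-methoxy-6-propylbenzoic trifluoroacetic anhydride F3; this acylium-type acylation has little steric demand and the chelated ortho hydroxyl does not compete. The product is 4-formyl-3-hydroxy-5-pentylphenyl 3-chloro-2-hydroxy-4-methoxy-6-propylbenzoate F4, and a Pinnick oxidation as in step 15 comes back to the route at 30 with no deprotection needed.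

Step 16. Hydrogenolysis could also remove the aryl chloride. The fallback sets out from 29 and gives up hydrogenation: cleave the chelated ortho benzyl ether with BCl3 (4 equiv) and pentamethylbenzene (3 equiv) in CH2Cl2 at −78 °C. This Lewis-acid debenzylation with a cation scavenger leaves C–Cl, the para methoxy group and the depside ester alone, and comes back to the route at 30. No new compound is made (F0).

**Further compounds**
F1 | step 2 | methyl 3,5-dibromo-2,4-dihydroxy-6-propylbenzoate | CCCc1c(Br)c(O)c(Br)c(O)c1C(=O)OC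
F2 | step 14 | 3-chloro-2-hydroxy-4-methoxy-6-propylbenzoic acid | CCCc1cc(OC)c(Cl)c(O)c1C(=O)O
F3 | step 14 | 3-chloro-2-hydroxy-4-methoxy-6-propylbenzoic trifluoroacetic anhydride | CCCc1cc(OC)c(Cl)c(O)c1C(=O)OC(=O)C(F)(F)F
F4 | step 14 | 4-formyl-3-hydroxy-5-pentylphenyl 3-chloro-2-hydroxy-4-methoxy-6-propylbenzoate | CCCCCc1cc(OC(=O)c2c(CCC)cc(OC)c(Cl)c2O)cc(O)c1C=O
F0 | step 16 | none | none
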